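**Retrosynthetic overview**

1. The target is traced back to a ring B dihydroxyquinone that carries ring A as a 3-benzyloxy-5-methoxy-4-methylphenyl group. Ring A is raised to the hydroxy-methoxy-quinone last (hydrogenolysis, (KSO3)2NO oxidation, Thiele–Winter acetoxylation, deacetylation in air).
2. The strategy rests on ring B, C(chain)=C(OH)–C(=O)–C(CH3)=C(OH)–C(=O). It is the bis-enol of a cyclohexane-1,2,4,5-tetraone whose CH3-bearing and chain-bearing carbons sit on either side of one C(=O)–C(=O) pair. Cutting their two bonds to the other C(=O)–C(=O) pair leaves an ethyl alkyl 1,2-diketone and diethyl oxalate.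
3. The diketone comes from an internal alkyne (KMnO4). The alkyne comes from Li2CuCl4-catalysed coupling of the ring A benzylic bromide with the Grignard reagent of 18-bromooctadec-3-yne (but-1-yne plus 1,14-dibromotetradecane). The bromide comes from 3,5-dimethoxy-4-methylbenzoic acid by reduction, thiolate mono-demethylation, benzylation and Appel bromination.
4. Ring order: ring A is present from the start as an arene, ring B is closed in step 8, and ring A is oxidised to its quinone after that.

Key step: step 8

Assumption: 3,5-dimethoxy-4-methylbenzoic acid and 1,14-dibromotetradecane are taken as purchasable, and both quinone rings are treated as their 2-hydroxy-1,4-quinone tautomers.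

**Route**

Step 1
Reactants: 1 3,5-dimethoxy-4-methylbenzoic acid
Product: 2 (3,5-dimethoxy-4-methylphenyl)methanol
Conditions: LiAlH4, THF, 0 °C to reflux; then H2O/NaOH work-up
Reagents that add atoms: none
Why: Hydride reduction of an aryl carboxylic acid to the benzylic alcohol; the aryl methyl ethers are inert to LiAlH4.

Step 2
Reactants: 2 (3,5-dimethoxy-4-methylphenyl)methanol
Product: 3 5-(hydroxymethyl)-3-methoxy-2-methylphenol
Conditions: NaSC2H5 (sodium ethanethiolate), DMF, 150 °C; then 1 M HCl
Reagents that add atoms: none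
Why: SN2 demethylation of an aryl methyl ether by thiolate should stop after one ether because the phenoxide formed deactivates the second, and the two methoxy groups are equivalent, so only one phenol can result.

Step 3
Reactants: 3 5-(hydroxymethyl)-3-methoxy-2-methylphenol
Product: 4 [3-(benzyloxy)-5-methoxy-4-methylphenyl]methanol
Conditions: BnBr, K2CO3, acetone, reflux
Reagents that add atoms: benzyl bromide, BrCc1ccccc1
Why: Williamson ether synthesis in which K2CO3 ionises only the phenol, so the benzylic alcohol should stay free.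

Step 4
Reactants: 4 [3-(benzyloxy)-5-methoxy-4-methylphenyl]methanol
Product: 5 1-(benzyloxy)-5-(bromomethyl)-3-methoxy-2-methylbenzene
Conditions: CBr4, PPh3, CH2Cl2, 0 °C
Reagents that add atoms: carbon tetrabromide, BrC(Br)(Br)Br
Why: Appel bromination converts the primary benzylic alcohol into the bromide under neutral conditions that spare the benzyl and methyl ethers.

Step 5
Reactants: 6 but-1-yne; 7 1,14-dibromotetradecane
Product: 9 18-bromooctadec-3-yne, via but-1-yn-1-yllithium 8 (not isolated)
Conditions: n-C4H9Li, THF, −78 °C; then 7 (threefold excess), DMPU, −78 to 25 °C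
Reagents that add atoms: none
Why: SN2 alkylation of a lithium acetylide by a primary alkyl bromide in a dipolar cosolvent; the excess of the symmetric dibromide should hold the reaction at mono-substitution, and unreacted 7 is recovered.

Step 6
Reactants: 9 18-bromooctadec-3-yne; 5 1-(benzyloxy)-5-(bromomethyl)-3-methoxy-2-methylbenzene
Product: 11 1-(benzyloxy)-3-methoxy-2-methyl-5-(nonadec-16-yn-1-yl)benzene, via alkynyl Grignard reagent 10 (not isolated)
Conditions: Mg, THF, 45 °C; then 5, Li2CuCl4 (cat.), THF, −40 to 0 °C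
Reagents that add atoms: none
Why: Copper-catalysed (Kochi-type) cross-coupling of a primary alkyl Grignard reagent with a benzylic bromide forms the sp3–sp3 bond, and the internal alkyne and the ethers tolerate the Grignard reagent.

Step 7
Reactants: 11 1-(benzyloxy)-3-methoxy-2-methyl-5-(nonadec-16-yn-1-yl)benzene
Product: 12 19-[3-(benzyloxy)-5-methoxy-4-methylphenyl]nonadecane-3,4-dione
Conditions: KMnO4, NaHCO3, MgSO4, acetone/H2O, 25 °C
Reagents that add atoms: potassium permanganate, [K+].[O-][Mn](=O)(=O)=O
Why: Permanganate oxidation of an internal dialkyl alkyne under neutral buffering should stop at the 1,2-diketone, the ethers and the arene being attacked far more slowly than the triple bond.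

Step 8
Reactants: 12 19-[3-(benzyloxy)-5-methoxy-4-methylphenyl]nonadecane-3,4-dione; 13 diethyl oxalate
Product: 16 2-{14-[3-(benzyloxy)-5-methoxy-4-methylphenyl]tetradecyl}-3,6-dihydroxy-5-methylcyclohexa-2,5-diene-1,4-dione, via open-chain triketo ester 14 (not isolated), via dipotassium quinonediolate 15 (not isolated)
Conditions: KOC(CH3)3 (excess), 13 (excess), THF, 0 °C, slow addition of 12; then 50 °C; then 1 M HCl
Reagents that add atoms: none
Why: Proposed new method: KOC(CH3)3 enolises 12 at one of the two CH2 groups flanking the 3,4-dione and the enolate C-acylates 13 to the triketo ester 14 (drawn for attack by the ethyl CH2; the adduct from the chain CH2 converges on the same ring), after which the other CH2 is enolised and acylated by the remaining ester carbonyl, and the resulting cyclohexane-1,2,4,5-tetraone is deprotonated twice to the quinonediolate 15, which HCl converts into 16. The closest known reactions are the alkoxide-mediated condensation of dialkyl ketones with diethyl oxalate that closes cyclopentane-1,2,4-triones and the cyclodimerisation of 2-oxo esters to 3,6-dialkyl-2,5-dihydroxybenzoquinones; here a 1,2-diketone supplies four ring carbons and one oxalate supplies two. Ring B closes by a 6-(enolendo)-exo-trig Claisen (Dieckmann-like) acylation, a favoured mode, and both new C–C bonds end at sp2 carbons, so no stereocentre is formed. The selectivity needed is crossed acylation over self-aldol of the diketone; it should be secured by keeping the non-enolisable oxalate and the base in excess, by adding 12 slowly at 0 °C, and by the fact that every step is reversible except the final double deprotonation to the doubly vinylogous carboxylate 15, which drains the equilibria. No regiochemical question arises because the oxalyl unit is symmetric and the two ring B oxygens need no differentiation, and the benzyl ether, the aryl methyl ether and the arene are inert to alkoxide.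

Step 9
Reactants: 16 2-{14-[3-(benzyloxy)-5-methoxy-4-methylphenyl]tetradecyl}-3,6-dihydroxy-5-methylcyclohexa-2,5-diene-1,4-dione
Product: 18 2,5-dihydroxy-3-[14-(3-hydroxy-5-methoxy-4-methylphenyl)tetradecyl]-6-methylcyclohexa-2,5-diene-1,4-dione, via tetrahydroxybenzene 17 (not isolated)
Conditions: H2 (1 atm), 10% Pd/C, THF/EtOAc, 25 °C; filtration; then air, 25 °C
Reagents that add atoms: none
Why: Hydrogenolysis of the benzyl aryl ether over Pd/C; ring B is reduced in passing to the tetrahydroxybenzene, which should autoxidise back to the dihydroxyquinone in air.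

Step 10
Reactants: 18 2,5-dihydroxy-3-[14-(3-hydroxy-5-methoxy-4-methylphenyl)tetradecyl]-6-methylcyclohexa-2,5-diene-1,4-dione
Product: 19 2,5-dihydroxy-3-[14-(5-methoxy-4-methyl-3,6-dioxocyclohexa-1,4-dien-1-yl)tetradecyl]-6-methylcyclohexa-2,5-diene-1,4-dione
Conditions: (KSO3)2NO, KH2PO4, acetone/H2O, 25 °C
Reagents that add atoms: potassium nitrosodisulfonate (KSO3)2NO, [K+].[K+].[O-]S(=O)(=O)N([O])S(=O)(=O)[O-]
Why: Teuber oxidation: the nitroxyl radical converts a phenol with a free para position into the para-quinone, while ring B, fully substituted and already at the quinone level, should be left alone.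

Step 11
Reactants: 19 2,5-dihydroxy-3-[14-(5-methoxy-4-methyl-3,6-dioxocyclohexa-1,4-dien-1-yl)tetradecyl]-6-methylcyclohexa-2,5-diene-1,4-dione
Product: 20 3-{14-[2,5-bis(acetyloxy)-4-methyl-3,6-dioxocyclohexa-1,4-dien-1-yl]tetradecyl}-5-methoxy-6-methylbenzene-1,2,4-triyl triacetate
Conditions: Ac2O, H2SO4 (cat.), 25 °C
Reagents that add atoms: acetic anhydride, CC(=O)OC(C)=O
Why: Thiele–Winter acetoxylation: acid-catalysed conjugate addition of acetate to the only unsubstituted carbon of the ring A quinone (the C–H next to the chain carbon), then enolisation and acetylation, gives the triacetoxyarene, while the two acidic hydroxyls of ring B are simply acetylated.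

Step 12
Reactants: 20 3-{14-[2,5-bis(acetyloxy)-4-methyl-3,6-dioxocyclohexa-1,4-dien-1-yl]tetradecyl}-5-methoxy-6-methylbenzene-1,2,4-triyl triacetate
Product: 22 2,5-dihydroxy-3-[14-(2-hydroxy-5-methoxy-4-methyl-3,6-dioxocyclohexa-1,4-dien-1-yl)tetradecyl]-6-methylcyclohexa-2,5-diene-1,4-dione (CNP0130251.0), via deacetylated trihydroxyarene 21 (not isolated)
Conditions: K2CO3, degassed CH3OH/THF, Ar, 25 °C; then air; then 1 M HCl
Reagents that add atoms: none
Why: Base-mediated transesterification removes the five acetates with methoxide as the only nucleophile, so the ring A methyl ether cannot be lost, and the 1,2,4-trihydroxyarene should autoxidise in air to the 2-hydroxy-1,4-quinone, the methyl ether fixing which oxygens become carbonyls.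

**Compound list**

1 | 3,5-dimethoxy-4-methylbenzoic acid | COc1cc(C(=O)O)cc(OC)c1C | starting material
2 | (3,5-dimethoxy-4-methylphenyl)methanol | COc1cc(CO)cc(OC)c1C | intermediate
3 | 5-(hydroxymethyl)-3-methoxy-2-methylphenol | COc1cc(CO)cc(O)c1C | intermediate
4 | [3-(benzyloxy)-5-methoxy-4-methylphenyl]methanol | COc1cc(CO)cc(OCc2ccccc2)c1C | intermediate
5 | 1-(benzyloxy)-5-(bromomethyl)-3-methoxy-2-methylbenzene | COc1cc(CBr)cc(OCc2ccccc2)c1C | intermediate
6 | but-1-yne | CCC#C | starting material
7 | 1,14-dibromotetradecane | BrCCCCCCCCCCCCCCBr | starting material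
8 | but-1-yn-1-yllithium | CCC#C[Li] | intermediate
9 | 18-bromooctadec-3-yne | CCC#CCCCCCCCCCCCCCCBr | intermediate
10 | bromo(octadec-15-yn-1-yl)magnesium | CCC#CCCCCCCCCCCCCCC[Mg]Br | intermediate
11 | 1-(benzyloxy)-3-methoxy-2-methyl-5-(nonadec-16-yn-1-yl)benzene | CCC#CCCCCCCCCCCCCCCCc1cc(OC)c(C)c(OCc2ccccc2)c1 | intermediate
12 | 19-[3-(benzyloxy)-5-methoxy-4-methylphenyl]nonadecane-3,4-dione | CCC(=O)C(=O)CCCCCCCCCCCCCCCc1cc(OC)c(C)c(OCc2ccccc2)c1 | intermediate
13 | diethyl oxalate | CCOC(=O)C(=O)OCC | starting material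
14 | ethyl 20-[3-(benzyloxy)-5-methoxy-4-methylphenyl]-3-methyl-2,4,5-trioxoicosanoate (open-chain mono-Claisen adduct, drawn for first acylation at the ethyl CH2; C3 racemic and enolisable) | CCOC(=O)C(=O)C(C)C(=O)C(=O)CCCCCCCCCCCCCCCc1cc(OC)c(C)c(OCc2ccccc2)c1 | intermediate
15 | dipotassium 2-{14-[3-(benzyloxy)-5-methoxy-4-methylphenyl]tetradecyl}-5-methyl-3,6-dioxocyclohexa-1,4-diene-1,4-diolate | [K+].[K+].CC1=C([O-])C(=O)C(CCCCCCCCCCCCCCc2cc(OC)c(C)c(OCc3ccccc3)c2)=C([O-])C1=O | intermediate
16 | 2-{14-[3-(benzyloxy)-5-methoxy-4-methylphenyl]tetradecyl}-3,6-dihydroxy-5-methylcyclohexa-2,5-diene-1,4-dione | CC1=C(O)C(=O)C(CCCCCCCCCCCCCCc2cc(OC)c(C)c(OCc3ccccc3)c2)=C(O)C1=O | intermediate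
17 | 3-[14-(3-hydroxy-5-methoxy-4-methylphenyl)tetradecyl]-6-methylbenzene-1,2,4,5-tetrol | Cc1c(O)c(O)c(CCCCCCCCCCCCCCc2cc(OC)c(C)c(O)c2)c(O)c1O | intermediate
18 | 2,5-dihydroxy-3-[14-(3-hydroxy-5-methoxy-4-methylphenyl)tetradecyl]-6-methylcyclohexa-2,5-diene-1,4-dione | CC1=C(O)C(=O)C(CCCCCCCCCCCCCCc2cc(OC)c(C)c(O)c2)=C(O)C1=O | intermediate
19 | 2,5-dihydroxy-3-[14-(5-methoxy-4-methyl-3,6-dioxocyclohexa-1,4-dien-1-yl)tetradecyl]-6-methylcyclohexa-2,5-diene-1,4-dione | CC1=C(O)C(=O)C(CCCCCCCCCCCCCCC2=CC(=O)C(C)=C(OC)C2=O)=C(O)C1=O | intermediate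
20 | 3-{14-[2,5-bis(acetyloxy)-4-methyl-3,6-dioxocyclohexa-1,4-dien-1-yl]tetradecyl}-5-methoxy-6-methylbenzene-1,2,4-triyl triacetate | CC(=O)OC1=C(C)C(=O)C(OC(C)=O)=C(CCCCCCCCCCCCCCc2c(OC(C)=O)c(OC(C)=O)c(C)c(OC)c2OC(C)=O)C1=O | intermediate
21 | 2,5-dihydroxy-3-methyl-6-[14-(2,3,6-trihydroxy-5-methoxy-4-methylphenyl)tetradecyl]cyclohexa-2,5-diene-1,4-dione | COc1c(C)c(O)c(O)c(CCCCCCCCCCCCCCC2=C(O)C(=O)C(C)=C(O)C2=O)c1O | intermediate
22 | 2,5-dihydroxy-3-[14-(2-hydroxy-5-methoxy-4-methyl-3,6-dioxocyclohexa-1,4-dien-1-yl)tetradecyl]-6-methylcyclohexa-2,5-diene-1,4-dione (CNP0130251.0, achiral) | COC1=C(C)C(=O)C(O)=C(CCCCCCCCCCCCCCC2=C(O)C(=O)C(C)=C(O)C2=O)C1=O | target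

**Step count and risks**

Total step count: 12. Longest linear sequence: 11 steps (steps 1 to 4, then 6 to 12); step 5 is a one-step side branch.

Steps most likely to fail:

1. Step 8 (new method). Self-aldol condensation of the diketone enolate may outrun the crossed acylation, or the sequence may stall after the first acylation without closing the ring. The fallback builds ring B from a preformed arene by known chemistry; it sets out from 5 and comes back at 16. Commercial 1,2,4,5-tetramethoxybenzene is lithiated (n-C4H9Li, THF, 0 °C) to (2,3,5,6-tetramethoxyphenyl)lithium F1 and methylated with CH3I to 1,2,4,5-tetramethoxy-3-methylbenzene F2. A second lithiation gives (2,3,5,6-tetramethoxy-4-methylphenyl)lithium F3, which is alkylated with excess commercial 1,13-dibromotridecane to 1-(13-bromotridecyl)-2,3,5,6-tetramethoxy-4-methylbenzene F4. Its Grignard reagent, bromo[13-(2,3,5,6-tetramethoxy-4-methylphenyl)tridecyl]magnesium F5, is coupled with 5 under Li2CuCl4 catalysis to 1-(benzyloxy)-3-methoxy-2-methyl-5-[14-(2,3,5,6-tetramethoxy-4-methylphenyl)tetradecyl]benzene F6. Oxidative demethylation with (NH4)2Ce(NO3)6 in CH3CN/H2O should give 2-{14-[3-(benzyloxy)-5-methoxy-4-methylphenyl]tetradecyl}-3,6-dimethoxy-5-methylcyclohexa-2,5-diene-1,4-dione F7, and NaOH in aqueous dioxane followed by HCl hydrolyses its two vinylogous esters to 16.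

2. Step 11. Acetate addition to the trisubstituted, methoxy-deactivated ring A quinone may be too slow, leaving time for acid-promoted exchange of the methyl ether or decomposition. The fallback places the oxygen by epoxidation and rearrangement; it sets out from 19 and comes back at 22. Nucleophilic epoxidation of the CH=C(chain) double bond of ring A (H2O2, Na2CO3, aqueous dioxane, 0 °C, kept short to spare ring B) should give racemic cis-fused 2,5-dihydroxy-3-[14-(3-methoxy-4-methyl-2,5-dioxo-7-oxabicyclo[4.1.0]hept-3-en-1-yl)tetradecyl]-6-methylcyclohexa-2,5-diene-1,4-dione F8. Acid-mediated epoxide opening with enolisation (cold concentrated H2SO4) then places the hydroxyl on the former C–H carbon and gives 22 directly.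

3. Step 7. Over-oxidation with C–C cleavage of the diketone to carboxylic acids, slow attack on the benzyl ether methylene, or poor solubility of the lipophilic alkyne may erode the oxidation. The fallback goes through a vicinal diol; it sets out from 11 and comes back at 12. Semi-hydrogenation (H2, Pd/CaCO3 poisoned with Pb(OAc)2, quinoline, EtOAc) should give 1-(benzyloxy)-3-methoxy-2-methyl-5-[(16Z)-nonadec-16-en-1-yl]benzene F9. Syn-dihydroxylation (OsO4 cat., NMO, acetone/H2O) gives rac-(3R,4S)-19-[3-(benzyloxy)-5-methoxy-4-methylphenyl]nonadecane-3,4-diol F10, and double Swern oxidation ((COCl)2, DMSO, Et3N, CH2Cl2, −78 °C) gives 12 without C–C cleavage.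

**Further compounds**

F1 | step 8 | (2,3,5,6-tetramethoxyphenyl)lithium | [Li]c1c(OC)c(OC)cc(OC)c1OC
F2 | step 8 | 1,2,4,5-tetramethoxy-3-methylbenzene | Cc1c(OC)c(OC)cc(OC)c1OC
F3 | step 8 | (2,3,5,6-tetramethoxy-4-methylphenyl)lithium | [Li]c1c(OC)c(OC)c(C)c(OC)c1OC
F4 | step 8 | 1-(13-bromotridecyl)-2,3,5,6-tetramethoxy-4-methylbenzene | Cc1c(OC)c(OC)c(CCCCCCCCCCCCCBr)c(OC)c1OC
F5 | step 8 | bromo[13-(2,3,5,6-tetramethoxy-4-methylphenyl)tridecyl]magnesium | Cc1c(OC)c(OC)c(CCCCCCCCCCCCC[Mg]Br)c(OC)c1OC
F6 | step 8 | 1-(benzyloxy)-3-methoxy-2-methyl-5-[14-(2,3,5,6-tetramethoxy-4-methylphenyl)tetradecyl]benzene | Cc1c(OC)c(OC)c(CCCCCCCCCCCCCCc2cc(OC)c(C)c(OCc3ccccc3)c2)c(OC)c1OC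
F7 | step 8 | 2-{14-[3-(benzyloxy)-5-methoxy-4-methylphenyl]tetradecyl}-3,6-dimethoxy-5-methylcyclohexa-2,5-diene-1,4-dione | COC1=C(C)C(=O)C(OC)=C(CCCCCCCCCCCCCCc2cc(OC)c(C)c(OCc3ccccc3)c2)C1=O
F8 | step 11 | racemic cis-fused 2,5-dihydroxy-3-[14-(3-methoxy-4-methyl-2,5-dioxo-7-oxabicyclo[4.1.0]hept-3-en-1-yl)tetradecyl]-6-methylcyclohexa-2,5-diene-1,4-dione (one enantiomer drawn) | O=C1[C@@H]2O[C@]2(CCCCCCCCCCCCCCC3=C(O)C(=O)C(C)=C(O)C3=O)C(=O)C(OC)=C1C
F9 | step 7 | 1-(benzyloxy)-3-methoxy-2-methyl-5-[(16Z)-nonadec-16-en-1-yl]benzene | CC/C=C\CCCCCCCCCCCCCCCc1cc(OC)c(C)c(OCc2ccccc2)c1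
F10 | step 7 | rac-(3R,4S)-19-[3-(benzyloxy)-5-methoxy-4-methylphenyl]nonadecane-3,4-diol (one enantiomer drawn) | CC[C@@H](O)[C@@H](O)CCCCCCCCCCCCCCCc1cc(OC)c(C)c(OCc2ccccc2)c1
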